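**Retrosynthetic overview**
1. The plan rests on the labd-8(17)-ene core: a trans-decalin (ring A = C1–C5, C10; ring B = C5–C10) whose quaternary C4 carries the equatorial C18 ester and the axial C19 methyl, with contiguous stereocentres C4, C5, C10, C9 and the exocyclic C8=C17 methylene.
2. End game: the C15 acid comes from selective hydrolysis of the 15,18-dimethyl ester, the C18 ester from a C18 silyl ether, and C3–H from a C3 hydroxyl (Barton–McCombie).
3. Key disconnection: C4–C5 and C10–C9, opening ring A and then ring B (formed in that order in one cationic cascade) to a (3S,4S)-epoxy diene ending in a trisubstituted allylsilane.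
4. The epoxide comes from Sharpless epoxidation of the E-allylic alcohol at C18; the C9–C11 bond from Negishi coupling of a vinyl iodide with the zinc reagent derived from methyl hydrogen (R)-3-methylglutarate (source of C13).
5. The vinyl iodide comes from silylmethyl carbocupration–iodination of a dienyne built from geranyl acetate (C18 oxygen by SeO2, C7–C9 by propargylation).

Key step: step 14

Remark: labdane numbering is used throughout; the allylsilane alkene C8=C9, in which C7 and C11 are trans, has the descriptor Z because CH2SiMe3 outranks C7.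

**Route**

Step 1
Reactants: 1 geranyl acetate
Product: 2 (2E,6E)-8-hydroxy-3,7-dimethylocta-2,6-dien-1-yl acetate
Conditions: SeO2 (cat.), salicylic acid (cat.), t-BuOOH, CH2Cl2, rt
Reagents that add atoms: tert-butyl hydroperoxide, CC(C)(C)OO (oxygen relayed by the SeO2 catalyst, O=[Se]=O)
Why: Sharpless–Umbreit allylic oxidation (ene reaction then [2,3]-sigmatropic shift) should hydroxylate the E-methyl of the distal trisubstituted alkene, because the allylic acetate deactivates the proximal alkene, and both E geometries stay intact.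

Step 2
Reactants: 2 (2E,6E)-8-hydroxy-3,7-dimethylocta-2,6-dien-1-yl acetate
Product: 3 (2E,6E)-8-[(tert-butyldimethylsilyl)oxy]-3,7-dimethylocta-2,6-dien-1-yl acetate
Conditions: TBSCl, imidazole, DMF, 0 °C to rt
Reagents that add atoms: tert-butyldimethylsilyl chloride, CC(C)(C)[Si](C)(C)Cl
Why: Imidazole-promoted silylation of a primary allylic alcohol is routine and masks the future C18 oxygen through the organometallic steps.

Step 3
Reactants: 3 (2E,6E)-8-[(tert-butyldimethylsilyl)oxy]-3,7-dimethylocta-2,6-dien-1-yl acetate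
Product: 4 (2E,6E)-8-[(tert-butyldimethylsilyl)oxy]-3,7-dimethylocta-2,6-dien-1-ol
Conditions: K2CO3 (cat.), MeOH, rt
Reagents that add atoms: none
Why: Base-catalysed transesterification (methanolysis) removes the acetate while the silyl ether is stable to carbonate in methanol.

Step 4
Reactants: 4 (2E,6E)-8-[(tert-butyldimethylsilyl)oxy]-3,7-dimethylocta-2,6-dien-1-ol
Product: 5 {[(2E,6E)-8-bromo-2,6-dimethylocta-2,6-dien-1-yl]oxy}(tert-butyl)dimethylsilane
Conditions: CBr4, PPh3, CH2Cl2, 0 °C
Reagents that add atoms: carbon tetrabromide, BrC(Br)(Br)Br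
Why: The Appel reaction converts the primary allylic alcohol into the bromide by SN2 displacement under neutral conditions, without allylic transposition or loss of the silyl ether.

Step 5
Reactants: 5 {[(2E,6E)-8-bromo-2,6-dimethylocta-2,6-dien-1-yl]oxy}(tert-butyl)dimethylsilane; 6 1-(trimethylsilyl)propyne
Product: 8 tert-butyldimethyl{[(2E,6E)-2,6-dimethyl-11-(trimethylsilyl)undeca-2,6-dien-10-yn-1-yl]oxy}silane, via 3-lithio-1-(trimethylsilyl)propyne 7 (not isolated)
Conditions: n-BuLi, THF, −78 °C; then 5, −78 to −20 °C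
Reagents that add atoms: none
Why: Alkylation of the lithiated silylpropyne (a propargyl anion equivalent) at the primary allylic bromide forms C6–C7 by SN2, and the C-silyl group suppresses allene formation.

Step 6
Reactants: 8 tert-butyldimethyl{[(2E,6E)-2,6-dimethyl-11-(trimethylsilyl)undeca-2,6-dien-10-yn-1-yl]oxy}silane
Product: 9 tert-butyl{[(2E,6E)-2,6-dimethylundeca-2,6-dien-10-yn-1-yl]oxy}dimethylsilane
Conditions: K2CO3, MeOH, rt
Reagents that add atoms: none
Why: Methanolysis cleaves the alkynyl C–Si bond selectively, since the O-silyl ether is inert to these conditions.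

Step 7
Reactants: 9 tert-butyl{[(2E,6E)-2,6-dimethylundeca-2,6-dien-10-yn-1-yl]oxy}dimethylsilane; 10 (trimethylsilyl)methylmagnesium chloride
Product: 13 tert-butyl{[(2E,6E,10Z)-11-iodo-2,6-dimethyl-10-[(trimethylsilyl)methyl]undeca-2,6,10-trien-1-yl]oxy}dimethylsilane, via (trimethylsilyl)methylcopper 11 (not isolated), via vinylcopper adduct 12 (not isolated)
Conditions: 10, CuBr·SMe2, Et2O/Me2S, −40 °C; then 9, −30 to 0 °C; then I2 (1 equiv), THF, −60 °C
Reagents that add atoms: iodine, II
Why: In this Normant carbocupration the silylmethylcopper should add syn across the terminal alkyne with the carbon group on the internal carbon, and iodinolysis with retention places iodine cis to CH2SiMe3, which fixes the C7/C11-trans geometry of the later C8=C9 alkene.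

Step 8
Reactants: 14 methyl hydrogen (R)-3-methylglutarate
Product: 15 methyl (3R)-5-hydroxy-3-methylpentanoate
Conditions: BH3·THF, THF, −15 to 0 °C; aqueous work-up
Reagents that add atoms: none
Why: Borane reduces the carboxylic acid chemoselectively beside the methyl ester, and the stereocentre, which is not enolisable, is untouched.

Step 9
Reactants: 15 methyl (3R)-5-hydroxy-3-methylpentanoate
Product: 16 methyl (3S)-5-iodo-3-methylpentanoate
Conditions: I2, PPh3, imidazole, CH2Cl2, 0 °C
Reagents that add atoms: iodine, II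
Why: Appel-type (Garegg–Samuelsson) iodination of the primary alcohol proceeds by SN2 away from the stereocentre, whose descriptor changes to S only because iodine raises the priority of that branch.

Step 10
Reactants: 13 tert-butyl{[(2E,6E,10Z)-11-iodo-2,6-dimethyl-10-[(trimethylsilyl)methyl]undeca-2,6,10-trien-1-yl]oxy}dimethylsilane; 16 methyl (3S)-5-iodo-3-methylpentanoate
Product: 18 methyl (3R,6Z,10E,14E)-16-[(tert-butyldimethylsilyl)oxy]-3,11,15-trimethyl-7-[(trimethylsilyl)methyl]hexadeca-6,10,14-trienoate, via [(3S)-5-methoxy-3-methyl-5-oxopentyl]zinc iodide 17 (not isolated)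
Conditions: 16, Zn dust (activated with BrCH2CH2Br and Me3SiCl), DMA, 40 °C; then 13, PdCl2(dppf) (5 mol%), THF/DMA, rt to 40 °C
Reagents that add atoms: none
Why: Negishi sp2–sp3 cross-coupling of the ester-tolerant alkylzinc iodide with the vinyl iodide forms C9–C11 with retention of the alkene geometry.

Step 11
Reactants: 18 methyl (3R,6Z,10E,14E)-16-[(tert-butyldimethylsilyl)oxy]-3,11,15-trimethyl-7-[(trimethylsilyl)methyl]hexadeca-6,10,14-trienoate
Product: 19 methyl (3R,6Z,10E,14E)-16-hydroxy-3,11,15-trimethyl-7-[(trimethylsilyl)methyl]hexadeca-6,10,14-trienoate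
Conditions: TBAF, AcOH, THF, 0 °C
Reagents that add atoms: none
Why: Buffered fluoride cleaves the unhindered primary O–Si bond much faster than the allylic C–SiMe3 bond at low temperature, and the methyl ester tolerates the buffered medium.

Step 12
Reactants: 19 methyl (3R,6Z,10E,14E)-16-hydroxy-3,11,15-trimethyl-7-[(trimethylsilyl)methyl]hexadeca-6,10,14-trienoate
Product: 20 methyl (3R,6Z,10E)-13-[(2S,3S)-3-(hydroxymethyl)-3-methyloxiran-2-yl]-3,11-dimethyl-7-[(trimethylsilyl)methyl]trideca-6,10-dienoate
Conditions: Ti(OiPr)4 (10 mol%), L-(+)-diethyl tartrate (12 mol%), t-BuOOH, 4 Å molecular sieves, CH2Cl2, −20 °C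
Reagents that add atoms: tert-butyl hydroperoxide, CC(C)(C)OO
Why: In the Katsuki–Sharpless asymmetric epoxidation, L-(+)-tartrate should direct oxygen to the face of the E-2-methylallylic alcohol that gives the (2S,3S)-epoxy alcohol (3S,4S in labdane numbering), and the alkenes without a directing hydroxyl, the allylsilane included, should not react.

Step 13
Reactants: 20 methyl (3R,6Z,10E)-13-[(2S,3S)-3-(hydroxymethyl)-3-methyloxiran-2-yl]-3,11-dimethyl-7-[(trimethylsilyl)methyl]trideca-6,10-dienoate
Product: 21 methyl (3R,6Z,10E)-13-[(2S,3S)-3-{[(tert-butyldimethylsilyl)oxy]methyl}-3-methyloxiran-2-yl]-3,11-dimethyl-7-[(trimethylsilyl)methyl]trideca-6,10-dienoate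
Conditions: TBSCl, imidazole, DMF, 0 °C
Reagents that add atoms: tert-butyldimethylsilyl chloride, CC(C)(C)[Si](C)(C)Cl
Why: Silylation under weakly basic conditions caps the hydroxyl without epoxide migration, so the Lewis acid of the next step meets only the epoxide, a hindered silyl ether and the ester.

Step 14
Reactants: 21 methyl (3R,6Z,10E)-13-[(2S,3S)-3-{[(tert-butyldimethylsilyl)oxy]methyl}-3-methyloxiran-2-yl]-3,11-dimethyl-7-[(trimethylsilyl)methyl]trideca-6,10-dienoate
Product: 22 methyl (13R)-18-[(tert-butyldimethylsilyl)oxy]-3β-hydroxylabd-8(17)-en-15-oate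
Conditions: MeAlCl2 (3 equiv), CH2Cl2, −78 °C; aqueous work-up
Reagents that add atoms: none
Why: MeAlCl2 binds the epoxide oxygen, the C4–O bond ionises with backside participation of the C5=C10 alkene, the C10 cation is captured by C9 of the allylsilane, and the β-silyl cation at C8 gives up Me3Si to chloride, leaving only the C8=C17 alkene; the closest known reaction type is the Lewis-acid-promoted epoxy-polyene cyclization terminated by a 2-substituted allylsilane. Ring A closes 6-endo at the epoxide (C5 to C4, both epoxide carbons in the ring) and ring B closes 6-endo-trig (C9 to C10) through a chair–chair fold. C4 is set by inversion at the epoxide carbon, so the CH2OSi group trans to the chain becomes equatorial C18 and the cis methyl axial C19, while C3 keeps its Sharpless-derived configuration as the equatorial 3β-oxygen. C5 and C10 follow from anti addition across the E-alkene (trans ring fusion), and C9 from the chair of ring B, in which the C7/C11-trans geometry of the allylsilane puts C11 equatorial. The step needs ring closure to outrun hydride shift to a C3 ketone and needs a single alkene regioisomer: the first is helped by the nucleophilic trisubstituted alkene poised for six-membered closure and by MeAlCl2, which also scavenges the protons that would protodesilylate, and the second is secured by silicon, which directs the elimination only towards C17.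

Step 15
Reactants: 22 methyl (13R)-18-[(tert-butyldimethylsilyl)oxy]-3β-hydroxylabd-8(17)-en-15-oate
Product: 23 methyl (13R)-18-[(tert-butyldimethylsilyl)oxy]-3β-[(1H-imidazol-1-ylcarbonothioyl)oxy]labd-8(17)-en-15-oate
Conditions: 1,1′-thiocarbonyldiimidazole, DMAP (cat.), ClCH2CH2Cl, 80 °C
Reagents that add atoms: 1,1′-thiocarbonyldiimidazole, S=C(n1ccnc1)n1ccnc1
Why: Thioacylation of the equatorial secondary alcohol (first half of the Barton–McCombie deoxygenation) runs without an alkoxide, which avoids 1,3-silyl migration from O18 to O3.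

Step 16
Reactants: 23 methyl (13R)-18-[(tert-butyldimethylsilyl)oxy]-3β-[(1H-imidazol-1-ylcarbonothioyl)oxy]labd-8(17)-en-15-oate
Product: 24 methyl (13R)-18-[(tert-butyldimethylsilyl)oxy]labd-8(17)-en-15-oate
Conditions: Bu3SnH, AIBN (cat.), toluene, 110 °C
Reagents that add atoms: none
Why: Barton–McCombie radical deoxygenation replaces the C3 oxygen by hydrogen through a secondary radical that has no β-leaving group and no alkene within reach.

Step 17
Reactants: 24 methyl (13R)-18-[(tert-butyldimethylsilyl)oxy]labd-8(17)-en-15-oate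
Product: 25 methyl (13R)-18-hydroxylabd-8(17)-en-15-oate
Conditions: HF·pyridine, pyridine, THF, 0 °C to rt
Reagents that add atoms: none
Why: Buffered HF cleaves the neopentyl-type silyl ether without hydrolysing the ester and should be too weakly acidic to isomerise the exocyclic alkene.

Step 18
Reactants: 25 methyl (13R)-18-hydroxylabd-8(17)-en-15-oate
Product: 26 methyl (13R)-18-oxolabd-8(17)-en-15-oate
Conditions: Dess–Martin periodinane, CH2Cl2, rt
Reagents that add atoms: none
Why: Dess–Martin oxidation takes the hindered primary alcohol to the aldehyde, which has no α-hydrogen and so cannot epimerise at C4.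

Step 19
Reactants: 26 methyl (13R)-18-oxolabd-8(17)-en-15-oate
Product: 27 (13R)-15-methoxy-15-oxolabd-8(17)-en-18-oic acid
Conditions: NaClO2, NaH2PO4, 2-methyl-2-butene, t-BuOH/H2O, rt
Reagents that add atoms: sodium chlorite, [Na+].[O-]Cl=O
Why: Pinnick oxidation converts the aldehyde into the acid while excess 2-methyl-2-butene traps HOCl before it can attack the C8=C17 alkene.

Step 20
Reactants: 27 (13R)-15-methoxy-15-oxolabd-8(17)-en-18-oic acid
Product: 28 dimethyl (13R)-labd-8(17)-ene-15,18-dioate
Conditions: MeI, K2CO3, DMF, rt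
Reagents that add atoms: iodomethane, CI
Why: O-Alkylation of the carboxylate (SN2 at methyl) is insensitive to the steric hindrance around the C18 carbonyl.

Step 21
Reactants: 28 dimethyl (13R)-labd-8(17)-ene-15,18-dioate
Product: 29 (13R)-18-methoxy-18-oxolabd-8(17)-en-15-oic acid
Conditions: LiOH, THF/MeOH/H2O, rt; then 1 M HCl
Reagents that add atoms: lithium hydroxide, [Li+].[OH-]
Why: Saponification by acyl addition should take place only at the unhindered C15 ester, since the C18 ester sits on the quaternary C4 and resists hydroxide at room temperature.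

**Compound list**
1 | geranyl acetate | CC(C)=CCC/C(C)=C/COC(C)=O | starting material
2 | (2E,6E)-8-hydroxy-3,7-dimethylocta-2,6-dien-1-yl acetate | OC/C(C)=C/CC/C(C)=C/COC(C)=O | intermediate
3 | (2E,6E)-8-[(tert-butyldimethylsilyl)oxy]-3,7-dimethylocta-2,6-dien-1-yl acetate | CC(C)(C)[Si](C)(C)OC/C(C)=C/CC/C(C)=C/COC(C)=O | intermediate
4 | (2E,6E)-8-[(tert-butyldimethylsilyl)oxy]-3,7-dimethylocta-2,6-dien-1-ol | CC(C)(C)[Si](C)(C)OC/C(C)=C/CC/C(C)=C/CO | intermediate
5 | {[(2E,6E)-8-bromo-2,6-dimethylocta-2,6-dien-1-yl]oxy}(tert-butyl)dimethylsilane | CC(C)(C)[Si](C)(C)OC/C(C)=C/CC/C(C)=C/CBr | intermediate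
6 | 1-(trimethylsilyl)propyne | CC#C[Si](C)(C)C | starting material
7 | 3-lithio-1-(trimethylsilyl)propyne | [Li]CC#C[Si](C)(C)C | intermediate (not isolated)
8 | tert-butyldimethyl{[(2E,6E)-2,6-dimethyl-11-(trimethylsilyl)undeca-2,6-dien-10-yn-1-yl]oxy}silane | CC(C)(C)[Si](C)(C)OC/C(C)=C/CC/C(C)=C/CCC#C[Si](C)(C)C | intermediate
9 | tert-butyl{[(2E,6E)-2,6-dimethylundeca-2,6-dien-10-yn-1-yl]oxy}dimethylsilane | CC(C)(C)[Si](C)(C)OC/C(C)=C/CC/C(C)=C/CCC#C | intermediate
10 | (trimethylsilyl)methylmagnesium chloride | C[Si](C)(C)C[Mg]Cl | starting material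
11 | (trimethylsilyl)methylcopper (as its MgBrCl complex) | C[Si](C)(C)C[Cu] | intermediate (not isolated)
12 | vinylcopper adduct, {(1Z,5E,9E)-11-[(tert-butyldimethylsilyl)oxy]-6,10-dimethyl-2-[(trimethylsilyl)methyl]undeca-1,5,9-trien-1-yl}copper | CC(C)(C)[Si](C)(C)OC/C(C)=C/CC/C(C)=C/CC/C(C[Si](C)(C)C)=C/[Cu] | intermediate (not isolated)
13 | tert-butyl{[(2E,6E,10Z)-11-iodo-2,6-dimethyl-10-[(trimethylsilyl)methyl]undeca-2,6,10-trien-1-yl]oxy}dimethylsilane | CC(C)(C)[Si](C)(C)OC/C(C)=C/CC/C(C)=C/CC/C(C[Si](C)(C)C)=C/I | intermediate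
14 | methyl hydrogen (R)-3-methylglutarate | OC(=O)C[C@@H](C)CC(=O)OC | starting material
15 | methyl (3R)-5-hydroxy-3-methylpentanoate | OCC[C@@H](C)CC(=O)OC | intermediate
16 | methyl (3S)-5-iodo-3-methylpentanoate | ICC[C@@H](C)CC(=O)OC | intermediate
17 | [(3S)-5-methoxy-3-methyl-5-oxopentyl]zinc iodide | I[Zn]CC[C@@H](C)CC(=O)OC | intermediate (not isolated)
18 | methyl (3R,6Z,10E,14E)-16-[(tert-butyldimethylsilyl)oxy]-3,11,15-trimethyl-7-[(trimethylsilyl)methyl]hexadeca-6,10,14-trienoate | CC(C)(C)[Si](C)(C)OC/C(C)=C/CC/C(C)=C/CC/C(C[Si](C)(C)C)=C/CC[C@@H](C)CC(=O)OC | intermediate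
19 | methyl (3R,6Z,10E,14E)-16-hydroxy-3,11,15-trimethyl-7-[(trimethylsilyl)methyl]hexadeca-6,10,14-trienoate | OC/C(C)=C/CC/C(C)=C/CC/C(C[Si](C)(C)C)=C/CC[C@@H](C)CC(=O)OC | intermediate
20 | methyl (3R,6Z,10E)-13-[(2S,3S)-3-(hydroxymethyl)-3-methyloxiran-2-yl]-3,11-dimethyl-7-[(trimethylsilyl)methyl]trideca-6,10-dienoate | OC[C@]1(C)O[C@H]1CC/C(C)=C/CC/C(C[Si](C)(C)C)=C/CC[C@@H](C)CC(=O)OC | intermediate
21 | methyl (3R,6Z,10E)-13-[(2S,3S)-3-{[(tert-butyldimethylsilyl)oxy]methyl}-3-methyloxiran-2-yl]-3,11-dimethyl-7-[(trimethylsilyl)methyl]trideca-6,10-dienoate | CC(C)(C)[Si](C)(C)OC[C@]1(C)O[C@H]1CC/C(C)=C/CC/C(C[Si](C)(C)C)=C/CC[C@@H](C)CC(=O)OC | intermediate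
22 | methyl (13R)-18-[(tert-butyldimethylsilyl)oxy]-3β-hydroxylabd-8(17)-en-15-oate (5α-H, 9α-H, 10β-methyl) | C=C1CC[C@@H]2[C@](C)(CC[C@H](O)[C@@]2(C)CO[Si](C)(C)C(C)(C)C)[C@H]1CC[C@@H](C)CC(=O)OC | intermediate
23 | methyl (13R)-18-[(tert-butyldimethylsilyl)oxy]-3β-[(1H-imidazol-1-ylcarbonothioyl)oxy]labd-8(17)-en-15-oate | C=C1CC[C@@H]2[C@](C)(CC[C@H](OC(=S)n3ccnc3)[C@@]2(C)CO[Si](C)(C)C(C)(C)C)[C@H]1CC[C@@H](C)CC(=O)OC | intermediate
24 | methyl (13R)-18-[(tert-butyldimethylsilyl)oxy]labd-8(17)-en-15-oate | C=C1CC[C@@H]2[C@](C)(CCC[C@@]2(C)CO[Si](C)(C)C(C)(C)C)[C@H]1CC[C@@H](C)CC(=O)OC | intermediate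
25 | methyl (13R)-18-hydroxylabd-8(17)-en-15-oate | C=C1CC[C@@H]2[C@](C)(CCC[C@@]2(C)CO)[C@H]1CC[C@@H](C)CC(=O)OC | intermediate
26 | methyl (13R)-18-oxolabd-8(17)-en-15-oate | C=C1CC[C@@H]2[C@](C)(CCC[C@@]2(C)C=O)[C@H]1CC[C@@H](C)CC(=O)OC | intermediate
27 | (13R)-15-methoxy-15-oxolabd-8(17)-en-18-oic acid | C=C1CC[C@@H]2[C@](C)(CCC[C@@]2(C)C(=O)O)[C@H]1CC[C@@H](C)CC(=O)OC | intermediate
28 | dimethyl (13R)-labd-8(17)-ene-15,18-dioate | C=C1CC[C@@H]2[C@](C)(CCC[C@@]2(C)C(=O)OC)[C@H]1CC[C@@H](C)CC(=O)OC | intermediate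
29 | (13R)-18-methoxy-18-oxolabd-8(17)-en-15-oic acid (CNP0135192.4) | C=C1CC[C@@H]2[C@](C)(CCC[C@@]2(C)C(=O)OC)[C@H]1CC[C@@H](C)CC(=O)O | target

**Step count and risk**

Total step count: 21. Longest linear sequence: 19 steps (steps 1–7 and 10–21 from geranyl acetate 1); the side-chain branch is steps 8–9.

Steps most likely to fail:

1. Step 14 (key step). The siloxymethyl group withdraws electron density from C4, so ionisation of the C4–O bond may be slow; a 1,2-hydride shift to a C3 ketone, chloride opening of the epoxide or arrest after ring A could then outrun the bicyclization. Fallback (sets out from 9, comes back at 22): replace cationic initiation by single-electron epoxide opening on a silicon-free analogue. Zirconium-catalysed methylalumination of 9 (Me3Al, Cp2ZrCl2, CH2Cl2) and iodinolysis give the vinyl iodide tert-butyl{[(2E,6E,10E)-11-iodo-2,6,10-trimethylundeca-2,6,10-trien-1-yl]oxy}dimethylsilane F1. Negishi coupling with 17 as in step 10 gives methyl (3R,6E,10E,14E)-16-[(tert-butyldimethylsilyl)oxy]-3,7,11,15-tetramethylhexadeca-6,10,14-trienoate F2. Fluoride desilylation gives methyl (3R,6E,10E,14E)-16-hydroxy-3,7,11,15-tetramethylhexadeca-6,10,14-trienoate F3. Sharpless epoxidation as in step 12 gives methyl (3R,6E,10E)-13-[(2S,3S)-3-(hydroxymethyl)-3-methyloxiran-2-yl]-3,7,11-trimethyltrideca-6,10-dienoate F4, and silylation gives methyl (3R,6E,10E)-13-[(2S,3S)-3-{[(tert-butyldimethylsilyl)oxy]methyl}-3-methyloxiran-2-yl]-3,7,11-trimethyltrideca-6,10-dienoate F5. Cp2TiCl (trivalent titanium, made from Cp2TiCl2 and Mn dust, THF, rt) then opens the epoxide homolytically. The tertiary C4 radical should close rings A and B by two 6-endo additions, and a second Cp2TiCl should turn the C8 radical into the exocyclic alkene, giving 22 after aqueous work-up. In this variant the C4 configuration rests on the equatorial preference of the larger CH2OSi group and no longer on the epoxide geometry.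

2. Step 7. The silylmethylcopper is a weakly nucleophilic organocopper, so syn addition to the unactivated alkyne may not take place, or the alkyne C–H may be metalated instead. Fallback (sets out from 9, comes back at 18): build the same alkene by two cross-couplings on a dihaloalkene. Iodination of 9 (N-iodosuccinimide, AgNO3 cat., acetone) gives the iodoalkyne tert-butyl{[(2E,6E)-11-iodo-2,6-dimethylundeca-2,6-dien-10-yn-1-yl]oxy}dimethylsilane F6. Anti-hydrobromination (LiBr, AcOH, Pd(OAc)2 cat.) should give the dihaloalkene tert-butyl{[(2E,6E,10Z)-10-bromo-11-iodo-2,6-dimethylundeca-2,6,10-trien-1-yl]oxy}dimethylsilane F7, with bromine on the internal carbon and cis to iodine. Negishi coupling of 17 at the more reactive C–I bond (PdCl2(dppf)) gives methyl (3R,6Z,10E,14E)-7-bromo-16-[(tert-butyldimethylsilyl)oxy]-3,11,15-trimethylhexadeca-6,10,14-trienoate F8. A second Negishi coupling with (trimethylsilyl)methylzinc chloride F9 (from 10 and ZnCl2; Pd(PtBu3)2, THF) replaces bromine with retention and gives 18; step 10 is then not needed.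

3. Step 11. Fluoride may attack the allylic C–SiMe3 bond and protodesilylate to the 1,1-disubstituted alkene in competition with O–Si cleavage. Fallback (sets out from 8, comes back at 19): remove both silyl groups before the allylsilane exists. TBAF in THF converts 8 into (2E,6E)-2,6-dimethylundeca-2,6-dien-10-yn-1-ol F10. Carbocupration–iodination under the conditions of step 7, with one further equivalent of 10 to take up the hydroxyl proton, gives (2E,6E,10Z)-11-iodo-2,6-dimethyl-10-[(trimethylsilyl)methyl]undeca-2,6,10-trien-1-ol F11. Negishi coupling with an excess of 17 (Pd(OAc)2, SPhos, THF/DMA), which tolerates the free hydroxyl, gives 19 directly.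

**Further compounds**
F1 | step 14 | tert-butyl{[(2E,6E,10E)-11-iodo-2,6,10-trimethylundeca-2,6,10-trien-1-yl]oxy}dimethylsilane | CC(C)(C)[Si](C)(C)OC/C(C)=C/CC/C(C)=C/CC/C(C)=C/I
F2 | step 14 | methyl (3R,6E,10E,14E)-16-[(tert-butyldimethylsilyl)oxy]-3,7,11,15-tetramethylhexadeca-6,10,14-trienoate | CC(C)(C)[Si](C)(C)OC/C(C)=C/CC/C(C)=C/CC/C(C)=C/CC[C@@H](C)CC(=O)OC
F3 | step 14 | methyl (3R,6E,10E,14E)-16-hydroxy-3,7,11,15-tetramethylhexadeca-6,10,14-trienoate | OC/C(C)=C/CC/C(C)=C/CC/C(C)=C/CC[C@@H](C)CC(=O)OC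
F4 | step 14 | methyl (3R,6E,10E)-13-[(2S,3S)-3-(hydroxymethyl)-3-methyloxiran-2-yl]-3,7,11-trimethyltrideca-6,10-dienoate | OC[C@]1(C)O[C@H]1CC/C(C)=C/CC/C(C)=C/CC[C@@H](C)CC(=O)OC
F5 | step 14 | methyl (3R,6E,10E)-13-[(2S,3S)-3-{[(tert-butyldimethylsilyl)oxy]methyl}-3-methyloxiran-2-yl]-3,7,11-trimethyltrideca-6,10-dienoate | CC(C)(C)[Si](C)(C)OC[C@]1(C)O[C@H]1CC/C(C)=C/CC/C(C)=C/CC[C@@H](C)CC(=O)OC
F6 | step 7 | tert-butyl{[(2E,6E)-11-iodo-2,6-dimethylundeca-2,6-dien-10-yn-1-yl]oxy}dimethylsilane | CC(C)(C)[Si](C)(C)OC/C(C)=C/CC/C(C)=C/CCC#CI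
F7 | step 7 | tert-butyl{[(2E,6E,10Z)-10-bromo-11-iodo-2,6-dimethylundeca-2,6,10-trien-1-yl]oxy}dimethylsilane | CC(C)(C)[Si](C)(C)OC/C(C)=C/CC/C(C)=C/CC/C(Br)=C/I
F8 | step 7 | methyl (3R,6Z,10E,14E)-7-bromo-16-[(tert-butyldimethylsilyl)oxy]-3,11,15-trimethylhexadeca-6,10,14-trienoate | CC(C)(C)[Si](C)(C)OC/C(C)=C/CC/C(C)=C/CC/C(Br)=C/CC[C@@H](C)CC(=O)OC
F9 | step 7 | (trimethylsilyl)methylzinc chloride | C[Si](C)(C)C[Zn]Cl
F10 | step 11 | (2E,6E)-2,6-dimethylundeca-2,6-dien-10-yn-1-ol | OC/C(C)=C/CC/C(C)=C/CCC#C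
F11 | step 11 | (2E,6E,10Z)-11-iodo-2,6-dimethyl-10-[(trimethylsilyl)methyl]undeca-2,6,10-trien-1-ol | OC/C(C)=C/CC/C(C)=C/CC/C(C[Si](C)(C)C)=C/I
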